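**Retrosynthetic overview**

- Locants: quinone ring C1 (C=O), C2 (OH), C3 (side chain), C4 (C=O), C5 (OMe), C6 (H); side chain C1' (CH2 on C3), C2' (acetoxy carbon, R), C3' onward.
- Feature used: four of the six ring carbons bear oxygen. C1–C4 with their three oxygens form the carbon–oxygen skeleton of a squaric ester, and C5(OMe)–C6(H) is a 2-methoxyvinyl unit.
- Key disconnection: C4–C5, the retro ring expansion of hydroquinone 19 to 4-hydroxy-4-[(Z)-2-methoxyvinyl]cyclobutenone 16. The only ring of the target is therefore made late, from the four-membered ring, in one thermal step.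
- Before it: C1–C6 (vinyllithium + cyclobutenedione 11), C3–C1' (β-oxido alkyllithium + di-tert-butyl squarate 5), C3'–C4' (dodecyl Grignard + (R)-epichlorohydrin, which supplies C2').
- After it: oxidation to the quinone, exchange of the silyl ether at C2' for the acetate, and acid removal of the tert-butyl group on O2 last.

Key step: step 7

Remark: the ring carbinol carbons made in steps 2 and 6 form as both epimers; each is destroyed again (steps 4 and 7), so these mixtures are carried on unseparated.

**Step 1**
Reactants: 1 1-bromododecane; 2 (R)-epichlorohydrin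
Product: 4 (R)-1-chloropentadecan-2-ol, via dodecylmagnesium bromide 3 (not isolated)
Conditions: Mg, THF, reflux; then CuI (10 mol%), 2, THF, −40 → 0 °C; sat. aq NH4Cl
Reagents that add atoms: none
Why: Copper-catalysed Grignard opening of the epoxide at its unsubstituted carbon (ring-opening alkylation) leaves the C–Cl bond and the stereocentre untouched, so the configuration of 2 is carried unchanged into 4.

**Step 2**
Reactants: 4 (R)-1-chloropentadecan-2-ol; 5 di-tert-butyl squarate
Product: 8 2,3-di-tert-butoxy-4-hydroxy-4-[(2R)-2-hydroxypentadecyl]cyclobut-2-en-1-one, via lithium (R)-1-chloropentadecan-2-olate 6 (not isolated), via β-oxido alkyllithium 7 (not isolated)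
Conditions: n-BuLi (1.0 equiv), THF, −78 °C; LiC10H8 (lithium naphthalenide, 2.0 equiv, pre-formed in THF, titrated to the end point), −78 °C; cannula into 5 (1.2 equiv), THF, −78 °C; sat. aq NH4Cl, −78 °C
Reagents that add atoms: none
Why: O-deprotonation then reductive lithiation of the C–Cl bond gives a primary alkyllithium whose β-oxygen is a lithium alkoxide (too poor a leaving group to eliminate at −78 °C), and this undergoes the usual 1,2-addition of organolithiums to one squarate carbonyl; C2' is not touched.

**Step 3**
Reactants: 8 2,3-di-tert-butoxy-4-hydroxy-4-[(2R)-2-hydroxypentadecyl]cyclobut-2-en-1-one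
Product: 9 2,3-di-tert-butoxy-4-[(2R)-2-(tert-butyldimethylsilyloxy)pentadecyl]-4-hydroxycyclobut-2-en-1-one
Conditions: TBSCl (1.2 equiv), imidazole, DMF, 0 °C → rt
Reagents that add atoms: tert-butyldimethylsilyl chloride (TBSCl), CC(C)(C)[Si](C)(C)Cl
Why: Silyl ether formation with TBSCl and imidazole takes the secondary alcohol only, because the tertiary ring carbinol is too hindered to be silylated under these conditions.

**Step 4**
Reactants: 9 2,3-di-tert-butoxy-4-[(2R)-2-(tert-butyldimethylsilyloxy)pentadecyl]-4-hydroxycyclobut-2-en-1-one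
Product: 11 3-tert-butoxy-4-[(2R)-2-(tert-butyldimethylsilyloxy)pentadecyl]cyclobut-3-ene-1,2-dione, via tertiary trifluoroacetate 10 (not isolated)
Conditions: TFAA (1.2 equiv), 2,6-lutidine, CH2Cl2, −78 → 0 °C; aq NaHCO3
Reagents that add atoms: none
Why: Trifluoroacetylation of the tertiary carbinol triggers ionisation to an alkoxy-stabilised cyclobutenyl cation that expels the tert-butyl group of the terminal tert-butoxy substituent as isobutene (the acid-mediated rearrangement of squarate 1,2-adducts to cyclobutenediones), while the lutidine buffer spares the remaining tert-butyl ether and the TBS ether.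

**Step 5**
Reactants: 12 methyl vinyl ether
Product: 14 (Z)-1-bromo-2-methoxyethene, via 1,2-dibromo-1-methoxyethane 13 (not isolated)
Conditions: Br2 (1.0 equiv), CH2Cl2, −78 °C; i-Pr2NEt (1.5 equiv), −78 °C → rt; fractional distillation
Reagents that add atoms: bromine, BrBr
Why: Bromine addition to the enol ether followed by amine-induced dehydrobromination (addition–elimination) gives the 2-bromovinyl ether, with the Z isomer favoured by the cis preference of 1,2-diheteroatom-substituted alkenes and residual E isomer removed on distillation.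

**Step 6**
Reactants: 14 (Z)-1-bromo-2-methoxyethene; 11 3-tert-butoxy-4-[(2R)-2-(tert-butyldimethylsilyloxy)pentadecyl]cyclobut-3-ene-1,2-dione
Product: 16 3-tert-butoxy-2-[(2R)-2-(tert-butyldimethylsilyloxy)pentadecyl]-4-hydroxy-4-[(Z)-2-methoxyvinyl]cyclobut-2-en-1-one, via (Z)-2-methoxyvinyllithium 15 (not isolated)
Conditions: 14 (1.2 equiv), t-BuLi (1.95 equiv per 14), Et2O, −78 °C; cannula into 11, THF, −78 °C; sat. aq NaHCO3, −78 → 0 °C; base-washed glassware, crude product used at once
Reagents that add atoms: none
Why: Bromine–lithium exchange with retention gives the internally chelated (Z)-vinyllithium, which cannot undergo anti β-elimination, and its 1,2-addition goes to the carbonyl next to the tert-butoxy-bearing carbon because the other carbonyl is deactivated as a vinylogous ester.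

**Step 7**
Reactants: 16 3-tert-butoxy-2-[(2R)-2-(tert-butyldimethylsilyloxy)pentadecyl]-4-hydroxy-4-[(Z)-2-methoxyvinyl]cyclobut-2-en-1-one
Product: 19 3-tert-butoxy-2-[(2R)-2-(tert-butyldimethylsilyloxy)pentadecyl]-6-methoxybenzene-1,4-diol, via dienylketene 17 (not isolated), via cyclohexa-2,4-dienone 18 (not isolated)
Conditions: degassed PhMe (0.02 M), 110 °C, Ar, base-washed glassware
Reagents that add atoms: none
Why: Heating opens the strained cyclobutenone by conrotatory 4π electrocyclic cleavage of the bond between the carbonyl carbon (future C4) and the carbinol carbon (future C1), giving dienylketene 17. The ketene carbon C4 then bonds to the methoxy-bearing vinyl terminus C5 in a thermal (disrotatory) 6π electrocyclisation, which forms the one new skeletal bond and closes the six-membered carbocycle as cyclohexa-2,4-dienone 18. Enolisation of 18 moves the C5 hydrogen to oxygen and gives the aromatic hydroquinone 19; release of four-ring strain and aromatisation make the cascade irreversible. The closest known reaction type is the Moore rearrangement of 4-alkenyl-4-hydroxycyclobutenones made from squarate esters. No lasting stereocentre is created, since the carbinol centre of 16 and the sp3 C5 of 18 are both erased and C2' is a remote spectator. The selectivity needed is inward rotation of the methoxyvinyl group so that the ketene forms cis to it, which the outward preference of the hydroxyl donor secures, while the oxygen pattern was fixed by the regiochemistry of step 6; because the Z-methoxy group points into the closing ring, refluxing p-xylene may be needed in place of toluene.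

**Step 8**
Reactants: 19 3-tert-butoxy-2-[(2R)-2-(tert-butyldimethylsilyloxy)pentadecyl]-6-methoxybenzene-1,4-diol
Product: 20 2-tert-butoxy-3-[(2R)-2-(tert-butyldimethylsilyloxy)pentadecyl]-5-methoxycyclohexa-2,5-diene-1,4-dione
Conditions: Ag2O (3 equiv), Na2SO4, Et2O, rt
Reagents that add atoms: none
Why: Mild two-electron oxidation of the electron-rich hydroquinone to the p-benzoquinone by Ag2O affects neither the silyl ether nor the tert-butyl ether.

**Step 9**
Reactants: 20 2-tert-butoxy-3-[(2R)-2-(tert-butyldimethylsilyloxy)pentadecyl]-5-methoxycyclohexa-2,5-diene-1,4-dione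
Product: 21 2-tert-butoxy-3-[(2R)-2-hydroxypentadecyl]-5-methoxycyclohexa-2,5-diene-1,4-dione
Conditions: HF·pyridine, pyridine, THF, 0 °C → rt (plastic vessel); product used directly
Reagents that add atoms: none
Why: Fluoride-mediated desilylation with pyridine-buffered HF·pyridine should cleave the secondary TBS ether without the basic conditions that quinones do not tolerate and without enough acidity to remove the tert-butyl group.

**Step 10**
Reactants: 21 2-tert-butoxy-3-[(2R)-2-hydroxypentadecyl]-5-methoxycyclohexa-2,5-diene-1,4-dione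
Product: 22 (2R)-1-(2-tert-butoxy-5-methoxy-3,6-dioxocyclohexa-1,4-dien-1-yl)pentadecan-2-yl acetate
Conditions: Ac2O, pyridine, DMAP (cat.), CH2Cl2, 0 °C → rt
Reagents that add atoms: acetic anhydride, CC(=O)OC(C)=O
Why: Pyridine/DMAP-catalysed esterification of the secondary alcohol is unambiguous because O2 is still capped as the tert-butyl ether, and C2' keeps its configuration since its C–O bond is not broken.

**Step 11**
Reactants: 22 (2R)-1-(2-tert-butoxy-5-methoxy-3,6-dioxocyclohexa-1,4-dien-1-yl)pentadecan-2-yl acetate
Product: 23 (2R)-1-(2-hydroxy-5-methoxy-3,6-dioxocyclohexa-1,4-dien-1-yl)pentadecan-2-yl acetate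
Conditions: TFA/CH2Cl2 (1:4), 0 °C → rt; evaporation
Reagents that add atoms: none
Why: Acidolysis of the tert-butyl vinylogous ester (loss of the tert-butyl cation as isobutene) unmasks the C2 hydroxyl, whereas the methyl vinylogous ester at C5 and the secondary acetate are stable to TFA.

**Compound list**

1 | 1-bromododecane | CCCCCCCCCCCCBr | starting material
2 | (R)-epichlorohydrin | ClC[C@H]1CO1 | starting material
3 | dodecylmagnesium bromide | CCCCCCCCCCCC[Mg]Br | intermediate (not isolated)
4 | (R)-1-chloropentadecan-2-ol | ClC[C@H](O)CCCCCCCCCCCCC | intermediate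
5 | di-tert-butyl squarate (3,4-di-tert-butoxycyclobut-3-ene-1,2-dione) | CC(C)(C)OC1=C(OC(C)(C)C)C(=O)C1=O | starting material
6 | lithium (R)-1-chloropentadecan-2-olate | ClC[C@H](O[Li])CCCCCCCCCCCCC | intermediate (not isolated)
7 | (S)-1-lithio-2-(lithiooxy)pentadecane (same spatial arrangement as 4; the descriptor changes because CH2Li ranks below the alkyl chain) | [Li]C[C@H](O[Li])CCCCCCCCCCCCC | intermediate (not isolated)
8 | 2,3-di-tert-butoxy-4-hydroxy-4-[(2R)-2-hydroxypentadecyl]cyclobut-2-en-1-one (both epimers at the ring carbinol) | CCCCCCCCCCCCC[C@H](CC1(O)C(OC(C)(C)C)=C(OC(C)(C)C)C1=O)O | intermediate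
9 | 2,3-di-tert-butoxy-4-[(2R)-2-(tert-butyldimethylsilyloxy)pentadecyl]-4-hydroxycyclobut-2-en-1-one (both epimers at the ring carbinol) | CCCCCCCCCCCCC[C@H](CC1(O)C(OC(C)(C)C)=C(OC(C)(C)C)C1=O)O[Si](C)(C)C(C)(C)C | intermediate
10 | 2,3-di-tert-butoxy-1-[(2R)-2-(tert-butyldimethylsilyloxy)pentadecyl]-4-oxocyclobut-2-en-1-yl trifluoroacetate | CCCCCCCCCCCCC[C@H](CC1(OC(=O)C(F)(F)F)C(OC(C)(C)C)=C(OC(C)(C)C)C1=O)O[Si](C)(C)C(C)(C)C | intermediate (not isolated)
11 | 3-tert-butoxy-4-[(2R)-2-(tert-butyldimethylsilyloxy)pentadecyl]cyclobut-3-ene-1,2-dione | CCCCCCCCCCCCC[C@H](CC1=C(OC(C)(C)C)C(=O)C1=O)O[Si](C)(C)C(C)(C)C | intermediate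
12 | methyl vinyl ether | COC=C | starting material
13 | 1,2-dibromo-1-methoxyethane | COC(Br)CBr | intermediate (not isolated)
14 | (Z)-1-bromo-2-methoxyethene | CO/C=C\Br | intermediate
15 | (Z)-2-methoxyvinyllithium | CO/C=C\[Li] | intermediate (not isolated)
16 | 3-tert-butoxy-2-[(2R)-2-(tert-butyldimethylsilyloxy)pentadecyl]-4-hydroxy-4-[(Z)-2-methoxyvinyl]cyclobut-2-en-1-one (both epimers at the ring carbinol) | CCCCCCCCCCCCC[C@H](CC1=C(OC(C)(C)C)C(O)(/C=C\OC)C1=O)O[Si](C)(C)C(C)(C)C | intermediate
17 | (3Z,5Z)-3-tert-butoxy-2-[(2R)-2-(tert-butyldimethylsilyloxy)pentadecyl]-4-hydroxy-6-methoxyhexa-1,3,5-trien-1-one (dienylketene) | CCCCCCCCCCCCC[C@H](CC(=C=O)/C(OC(C)(C)C)=C(O)\C=C/OC)O[Si](C)(C)C(C)(C)C | intermediate (not isolated)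
18 | 3-tert-butoxy-2-[(2R)-2-(tert-butyldimethylsilyloxy)pentadecyl]-4-hydroxy-6-methoxycyclohexa-2,4-dien-1-one (both epimers at C6) | CCCCCCCCCCCCC[C@H](CC1=C(OC(C)(C)C)C(O)=CC(OC)C1=O)O[Si](C)(C)C(C)(C)C | intermediate (not isolated)
19 | 3-tert-butoxy-2-[(2R)-2-(tert-butyldimethylsilyloxy)pentadecyl]-6-methoxybenzene-1,4-diol | CCCCCCCCCCCCC[C@H](Cc1c(OC(C)(C)C)c(O)cc(OC)c1O)O[Si](C)(C)C(C)(C)C | intermediate
20 | 2-tert-butoxy-3-[(2R)-2-(tert-butyldimethylsilyloxy)pentadecyl]-5-methoxycyclohexa-2,5-diene-1,4-dione | CCCCCCCCCCCCC[C@H](CC1=C(OC(C)(C)C)C(=O)C=C(OC)C1=O)O[Si](C)(C)C(C)(C)C | intermediate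
21 | 2-tert-butoxy-3-[(2R)-2-hydroxypentadecyl]-5-methoxycyclohexa-2,5-diene-1,4-dione | CCCCCCCCCCCCC[C@H](CC1=C(OC(C)(C)C)C(=O)C=C(OC)C1=O)O | intermediate
22 | (2R)-1-(2-tert-butoxy-5-methoxy-3,6-dioxocyclohexa-1,4-dien-1-yl)pentadecan-2-yl acetate | CCCCCCCCCCCCC[C@H](CC1=C(OC(C)(C)C)C(=O)C=C(OC)C1=O)OC(C)=O | intermediate
23 | (2R)-1-(2-hydroxy-5-methoxy-3,6-dioxocyclohexa-1,4-dien-1-yl)pentadecan-2-yl acetate (CNP0332196.1) | CCCCCCCCCCCCC[C@H](CC1=C(O)C(=O)C=C(OC)C1=O)OC(C)=O | target

**Step count**

Total: 11 steps. Longest linear sequence: 10 steps (steps 1–4 and 6–11); step 5 is a one-step side branch.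

**Steps most likely to fail**

Step 2. Electron transfer from the radical-anion reductant or from the alkyllithium to the easily reduced squarate, and β-elimination of the dilithio reagent on warming, could erode the 1,2-addition. The fallback sets out from 4 and comes back at 8. A Finkelstein exchange (NaI, butanone, reflux) would give (R)-1-iodopentadecan-2-ol F1. O-Lithiation with MeLi in Et2O at −78 °C would give lithium (R)-1-iodopentadecan-2-olate F2. Iodine–lithium exchange with t-BuLi (2 equiv, −78 °C) would then produce the same reagent 7 by halogen–metal exchange, with no dissolving-metal reductant present when 5 is added; addition to 5 and quench as before should give 8.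

Step 6. β-Elimination of the vinyllithium (loss of lithium methoxide), incomplete halogen–lithium exchange, or loss of selectivity between the two ring carbonyls could defeat the addition. The fallback sets out from 11, with 14 as the two-carbon source, and comes back at 16. Treatment of 14 with LiN(i-Pr)2 (2 equiv, THF, −78 → 0 °C) should cause anti-dehydrobromination and deprotonation to lithium methoxyacetylide F3, a robust nucleophile with no β-leaving group. Its addition to 11 at −78 °C should follow the same carbonyl preference and give 3-tert-butoxy-2-[(2R)-2-(tert-butyldimethylsilyloxy)pentadecyl]-4-hydroxy-4-(methoxyethynyl)cyclobut-2-en-1-one F4. Semi-hydrogenation (H2, Pd on CaCO3 poisoned with Pb(OAc)2, quinoline, EtOAc, 0 °C) adds hydrogen syn and should deliver the cis enol ether 16.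

Step 7. Ionisation or dehydration of the free tertiary allylic carbinol beside the enol ether could compete with ring opening, and closure could be slow because the Z-methoxy group points into the forming ring. The fallback sets out from 16 and comes back at 19. The carbinol would be capped (TMSCl, imidazole, CH2Cl2, 0 °C) as 3-tert-butoxy-2-[(2R)-2-(tert-butyldimethylsilyloxy)pentadecyl]-4-[(Z)-2-methoxyvinyl]-4-(trimethylsilyloxy)cyclobut-2-en-1-one F5. F5 can be heated harder (p-xylene, 138 °C) without ionisation, and the siloxy group still rotates outward. The ring expansion should then give 3-tert-butoxy-2-[(2R)-2-(tert-butyldimethylsilyloxy)pentadecyl]-6-methoxy-4-(trimethylsilyloxy)phenol F6. Brief K2CO3/MeOH at 0 °C removes the aryl trimethylsilyl ether, leaves the alkyl TBS ether, and gives 19.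

**Further compounds**

F1 | step 2 | (R)-1-iodopentadecan-2-ol | IC[C@H](O)CCCCCCCCCCCCC
F2 | step 2 | lithium (R)-1-iodopentadecan-2-olate | IC[C@H](O[Li])CCCCCCCCCCCCC
F3 | step 6 | lithium methoxyacetylide | [Li]C#COC
F4 | step 6 | 3-tert-butoxy-2-[(2R)-2-(tert-butyldimethylsilyloxy)pentadecyl]-4-hydroxy-4-(methoxyethynyl)cyclobut-2-en-1-one | CCCCCCCCCCCCC[C@H](CC1=C(OC(C)(C)C)C(O)(C#COC)C1=O)O[Si](C)(C)C(C)(C)C
F5 | step 7 | 3-tert-butoxy-2-[(2R)-2-(tert-butyldimethylsilyloxy)pentadecyl]-4-[(Z)-2-methoxyvinyl]-4-(trimethylsilyloxy)cyclobut-2-en-1-one | CCCCCCCCCCCCC[C@H](CC1=C(OC(C)(C)C)C(O[Si](C)(C)C)(/C=C\OC)C1=O)O[Si](C)(C)C(C)(C)C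
F6 | step 7 | 3-tert-butoxy-2-[(2R)-2-(tert-butyldimethylsilyloxy)pentadecyl]-6-methoxy-4-(trimethylsilyloxy)phenol | CCCCCCCCCCCCC[C@H](Cc1c(OC(C)(C)C)c(O[Si](C)(C)C)cc(OC)c1O)O[Si](C)(C)C(C)(C)C
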